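Each fisetinidol unit is disconnected at O1, which in ring C lies between C8a of ring A and C2; without O1, ring C is a 1-indanone in which the carbonyl carbon is the future C2 and is bonded directly to C8a. Both units are therefore built as indanones on C6 and C8 of benzylated catechin, where the cis C3-oxygen/C4-aryl pair is fixed by reducing a flat 1,2-dione. The key step then inserts both O1 atoms in one operation: twofold Baeyer–Villiger oxidation of the bis(cis-2-acetoxy-3-aryl-1-indanone) gives the bis(cis-3-acetoxy-4-aryl-chroman-2-one). Arylation at C2 and deprotection complete the trimer.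

Key step: step 12

Remarks
- The target SMILES is read as fisetinidol-(4β→6)-catechin-(8←4β)-fisetinidol: both upper units are (2R,3S,4R), that is 2,3-trans and 3,4-cis, and the catechin unit is (2R,3S). The constitution and configuration needed no correction.
- Assumption: the (S,S)-configured ruthenium catalyst of step 10 is taken to give the (2S) carbinol; if a single-unit model shows the opposite sense, its antipode is used.
- Simple reagents (benzyl bromide, NBS and the like) are not numbered; they are named under "Reagents that add atoms". Indanone locants count the carbonyl carbon as C1.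

Step 1
Reactants: 1 (+)-catechin
Product: 2 (2R,3S)-5,7,3',4'-tetra-O-benzylcatechin
Conditions: BnBr (4.4 equiv), K2CO3, DMF, 0 °C → rt
Reagents that add atoms: benzyl bromide, BrCc1ccccc1
Why: Williamson etherification; carbonate deprotonates only the four phenols, so the C3 alcohol stays free and C2/C3 are untouched.

Step 2
Reactants: 2 (2R,3S)-5,7,3',4'-tetra-O-benzylcatechin
Product: 3 (2R,3S)-3,5,7,3',4'-penta-O-benzylcatechin
Conditions: NaH, BnBr, n-Bu4NI (cat.), DMF, 0 °C → rt
Reagents that add atoms: benzyl bromide, BrCc1ccccc1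
Why: Williamson etherification of the secondary alkoxide; no stereocentre is involved.

Step 3
Reactants: 3 penta-O-benzylcatechin
Product: 4 6,8-dibromo-penta-O-benzylcatechin
Conditions: NBS (2.1 equiv), CH2Cl2, −20 °C → rt, dark
Reagents that add atoms: N-bromosuccinimide, O=C1CCC(=O)N1Br
Why: electrophilic aromatic bromination; the two free positions of the phloroglucinol-type ring A (C8, then C6) are far more nucleophilic than ring B.

Step 4
Reactants: 4 6,8-dibromo-penta-O-benzylcatechin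
Product: 6 penta-O-benzylcatechin-6,8-dicarbaldehyde, via 6,8-dilithio-penta-O-benzylcatechin 5 (not isolated)
Conditions: t-BuLi (4.4 equiv), THF, −78 °C; DMF (excess), −78 → 0 °C; H2O
Reagents that add atoms: N,N-dimethylformamide, CN(C)C=O
Why: twofold bromine–lithium exchange followed by Bouveault formylation; each aryllithium is held by its two flanking oxygen atoms, and the amino alkoxides release the aldehydes only on work-up.

Step 5
Reactants: 7 1-[3-(benzyloxy)phenyl]ethanone
Product: 8 1-[5-(benzyloxy)-2-bromophenyl]ethanone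
Conditions: NBS (1.05 equiv), MeCN, rt, dark
Reagents that add atoms: N-bromosuccinimide, O=C1CCC(=O)N1Br
Why: electrophilic aromatic bromination para to the benzyloxy group (ortho to the acetyl group), the usual outcome for 3-alkoxyacetophenones.

Step 6
Reactants: 6 penta-O-benzylcatechin-6,8-dicarbaldehyde and 8 1-[5-(benzyloxy)-2-bromophenyl]ethanone (2.3 equiv)
Product: 9 6,8-bis[(E)-3-(5-benzyloxy-2-bromophenyl)-3-oxoprop-1-enyl]-penta-O-benzylcatechin
Conditions: KOH, EtOH/THF, rt
Reagents that add atoms: none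
Why: Claisen–Schmidt aldol condensation; dehydration of the aldols gives the E-enones, and the flavan centres carry no acidic hydrogen.

Step 7
Reactants: 9 bis-chalcone
Product: 10 6,8-bis(6-benzyloxy-1-oxoindan-3-yl)-penta-O-benzylcatechin (mixture of epimers at both indane C3)
Conditions: Pd(OAc)2 (10 mol%), PPh3 (25 mol%), HCO2Na, DMF, 90 °C
Reagents that add atoms: none
Why: intramolecular reductive Heck cyclisation, known for 2'-bromochalcones: zerovalent palladium inserts into each C–Br bond, the aryl group adds to the enone β-carbon and formate reduces the palladium enolate; the two new C3 centres form without control, which is harmless because step 9 makes them trigonal again.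

Step 8
Reactants: 10 bis(3-arylindan-1-one)
Product: 12 6,8-bis(6-benzyloxy-2-hydroxy-1-oxoindan-3-yl)-penta-O-benzylcatechin (stereoisomer mixture at indane C2 and C3), via bis(potassium enolate) 11 (not isolated)
Conditions: KN(SiMe3)2 (2.4 equiv), THF, −78 °C; 2-(phenylsulfonyl)-3-phenyloxaziridine (2.6 equiv), −78 °C; H2O
Reagents that add atoms: 2-(phenylsulfonyl)-3-phenyloxaziridine, O=S(=O)(c1ccccc1)N1OC1c1ccccc1
Why: enolate hydroxylation with an N-sulfonyloxaziridine (Davis oxidation); oxygen should enter anti to the C3 aryl group, but the configuration is irrelevant because step 9 removes both centres.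

Step 9
Reactants: 12 bis(2-hydroxy-3-arylindan-1-one)
Product: 13 6,8-bis(6-benzyloxy-2-hydroxy-1-oxo-1H-inden-3-yl)-penta-O-benzylcatechin (bis-diosphenol; side units achiral)
Conditions: Dess–Martin periodinane, CH2Cl2, rt
Reagents that add atoms: none
Why: Dess–Martin oxidation of each α-ketol to the 1,2-diketone, which enolises towards C3 to the conjugated 2-hydroxyindenone, so the mixture of the preceding steps converges on one compound.

Step 10
Reactants: 13 bis-diosphenol
Product: 14 6,8-bis[(2S,3R)-6-benzyloxy-2-hydroxy-1-oxoindan-3-yl]-penta-O-benzylcatechin (2-OH cis to the 3-aryl group)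
Conditions: RuCl(p-cymene)[(S,S)-TsDPEN] (5 mol% per dione), HCO2H/Et3N (5:2), CH2Cl2, 10 °C
Reagents that add atoms: none
Why: Noyori-type asymmetric transfer hydrogenation with dynamic kinetic resolution, the closest known cases being 1,2-diketones and α-keto esters with an enolisable neighbouring centre: the amine interconverts the enol with both C3 epimers of the 1,2-diketone, the ruthenium hydride reduces the C2 carbonyl (not conjugated with the arene and therefore the more electrophilic) on the face anti to the C3 aryl group so that oxygen and aryl end cis, and the catalyst chooses the carbonyl face and thereby the C3 epimer, while the low temperature should leave the C1 aryl ketone untouched.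

Step 11
Reactants: 14 bis(cis-2-hydroxy-3-arylindan-1-one)
Product: 15 6,8-bis[(2S,3R)-2-acetoxy-6-benzyloxy-1-oxoindan-3-yl]-penta-O-benzylcatechin (cis)
Conditions: Ac2O, pyridine, DMAP (cat.), CH2Cl2, 0 °C
Reagents that add atoms: acetic anhydride, CC(=O)OC(C)=O
Why: O-acetylation under weakly basic conditions, which should not epimerise the α-centre C2.

Step 12
Reactants: 15 bis(cis-2-acetoxy-3-arylindan-1-one)
Product: 16 6,8-bis[(3S,4R)-3-acetoxy-7-benzyloxy-2-oxochroman-4-yl]-penta-O-benzylcatechin (3,4-cis)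
Conditions: mCPBA (6 equiv), Na2HPO4, CH2Cl2, 0 °C → rt, dark
Reagents that add atoms: 3-chloroperoxybenzoic acid, O=C(OO)c1cccc(Cl)c1
Why: Baeyer–Villiger oxidation: the peracid adds to each C1 carbonyl to give a Criegee adduct, and the aryl carbon C7a, antiperiplanar to the breaking O–O bond, shifts from C1 to oxygen as 3-chlorobenzoate leaves; the closest known reaction is the conversion of 1-indanones into 3,4-dihydrocoumarins by peracids. Each six-membered lactone ring arises by ring enlargement, the 1,2-aryl shift placing one oxygen into the C1–C7a bond of the five-membered ring, so no separate cyclisation is involved. No stereocentre is formed: C2 and C3 of each indanone take no part in the shift and the phosphate buffer prevents enolisation at C2, so the cis pair is carried over unchanged as C3 and C4 of the lactone. The selectivity needed is migration of the aryl carbon instead of C2, and it is secured by the acetoxy group, whose inductive pull makes C2 a poor bearer of the positive charge that builds up on the migrating atom while its oxygen lone pair is engaged by the ester carbonyl. The peracid must also spare the alkoxyarenes, which is helped by the fully substituted ring A of the catechin core and by the buffered, acid-free medium.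

Step 13
Reactants: 16 bis(cis-3-acetoxy-4-arylchroman-2-one)
Product: 18 6,8-bis[(3S,4R)-2,3-diacetoxy-7-benzyloxychroman-4-yl]-penta-O-benzylcatechin (anomer mixture at both C2), via bis(diisobutylaluminium lactolate) 17 (not isolated)
Conditions: i-Bu2AlH (2.4 equiv), CH2Cl2, −78 °C; pyridine, DMAP, Ac2O, −78 → 0 °C; KNaC4H4O6 (aq)
Reagents that add atoms: acetic anhydride, CC(=O)OC(C)=O
Why: reductive acetylation of a lactone: the aluminium hemiacetal from hydride addition to the aryl lactone persists at −78 °C and is acetylated in the same flask, so no free lactol or hydroxy aldehyde can epimerise C3, any C3 acetate lost to the hydride is restored, and the uncontrolled C2 centres become trigonal again in step 14.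

Step 14
Reactants: 18 bis(2,3-diacetoxychroman) and 19 1,2-bis(benzyloxy)benzene (30 equiv)
Product: 20 6,8-bis[(2R,3S,4R)-3-acetoxy-7-benzyloxy-2-(3,4-dibenzyloxyphenyl)chroman-4-yl]-penta-O-benzylcatechin (each upper unit 2,3-trans-3,4-cis)
Conditions: BF3·OEt2 (3 equiv), CH2Cl2, −40 → 0 °C
Reagents that add atoms: none
Why: Friedel–Crafts C-arylation of an anomeric acetate, as in aryl C-glycoside synthesis: ionisation gives the oxocarbenium ion, which the cis C3 acetate captures as a bicyclic acetoxonium ion, so the arene (reacting para to one benzyloxy group, in large excess to outrun the substrate's own arenes) enters C2 from the opposite face, trans to both the C3 acetate and the C4 aryl group, neighbouring-group and steric control acting in the same direction.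

Step 15
Reactants: 20 protected trimer diacetate
Product: 21 6,8-bis[(2R,3S,4R)-7-benzyloxy-2-(3,4-dibenzyloxyphenyl)-3-hydroxychroman-4-yl]-penta-O-benzylcatechin
Conditions: K2CO3, MeOH/THF, rt
Reagents that add atoms: none
Why: Zemplén-type transesterification removes the two secondary acetates; benzyl ethers and all stereocentres are inert to methoxide.

Step 16
Reactants: 21 undeca-O-benzyl trimer
Product: 22 fisetinidol-(4β→6)-catechin-(8←4β)-fisetinidol (target)
Conditions: H2 (1 atm), Pd(OH)2/C, THF/MeOH/H2O, rt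
Reagents that add atoms: none
Why: hydrogenolysis of the eleven benzyl ethers; the benzylic C2–O1 and C4–aryl bonds of flavans should survive these mild conditions, as in deprotections of benzylated proanthocyanidins.

Compound list
1 | (+)-catechin, (2R,3S) | Oc1cc(O)c2c(c1)O[C@H](c1ccc(O)c(O)c1)[C@@H](O)C2 | starting material
2 | (2R,3S)-5,7,3',4'-tetra-O-benzylcatechin (3-OH free) | c9ccccc9COc1cc(OCc9ccccc9)c2c(c1)O[C@H](c1ccc(OCc9ccccc9)c(OCc9ccccc9)c1)[C@@H](O)C2 | intermediate
3 | (2R,3S)-3,5,7,3',4'-penta-O-benzylcatechin | c9ccccc9COc1cc(OCc9ccccc9)c2c(c1)O[C@H](c1ccc(OCc9ccccc9)c(OCc9ccccc9)c1)[C@@H](OCc9ccccc9)C2 | intermediate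
4 | 6,8-dibromo-penta-O-benzylcatechin | Brc1c(OCc9ccccc9)c2c(c(Br)c1OCc9ccccc9)O[C@H](c1ccc(OCc9ccccc9)c(OCc9ccccc9)c1)[C@@H](OCc9ccccc9)C2 | intermediate
5 | 6,8-dilithio-penta-O-benzylcatechin | [Li]c1c(OCc9ccccc9)c2c(c([Li])c1OCc9ccccc9)O[C@H](c1ccc(OCc9ccccc9)c(OCc9ccccc9)c1)[C@@H](OCc9ccccc9)C2 | intermediate (not isolated)
6 | penta-O-benzylcatechin-6,8-dicarbaldehyde | O=Cc1c(OCc9ccccc9)c2c(c(C=O)c1OCc9ccccc9)O[C@H](c1ccc(OCc9ccccc9)c(OCc9ccccc9)c1)[C@@H](OCc9ccccc9)C2 | intermediate
7 | 1-[3-(benzyloxy)phenyl]ethanone | CC(=O)c1cccc(OCc2ccccc2)c1 | starting material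
8 | 1-[5-(benzyloxy)-2-bromophenyl]ethanone | CC(=O)c1cc(OCc2ccccc2)ccc1Br | intermediate
9 | 6,8-bis[(E)-3-(5-benzyloxy-2-bromophenyl)-3-oxoprop-1-enyl]-penta-O-benzylcatechin | O=C(/C=C/c1c(OCc9ccccc9)c2c(c(/C=C/C(=O)c3cc(OCc9ccccc9)ccc3Br)c1OCc9ccccc9)O[C@H](c1ccc(OCc9ccccc9)c(OCc9ccccc9)c1)[C@@H](OCc9ccccc9)C2)c1cc(OCc9ccccc9)ccc1Br | intermediate
10 | 6,8-bis(6-benzyloxy-1-oxoindan-3-yl)-penta-O-benzylcatechin, epimer mixture at both indane C3 | c9ccccc9COc1ccc2c(c1)C(=O)CC2c1c(OCc9ccccc9)c2c(c(C3CC(=O)c4cc(OCc9ccccc9)ccc43)c1OCc9ccccc9)O[C@H](c1ccc(OCc9ccccc9)c(OCc9ccccc9)c1)[C@@H](OCc9ccccc9)C2 | intermediate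
11 | bis(potassium enolate) of 10 (C1–O−, C1=C2 in each indane) | [K+].[K+].c9ccccc9COc1ccc2c(c1)C([O-])=CC2c1c(OCc9ccccc9)c2c(c(C3C=C([O-])c4cc(OCc9ccccc9)ccc43)c1OCc9ccccc9)O[C@H](c1ccc(OCc9ccccc9)c(OCc9ccccc9)c1)[C@@H](OCc9ccccc9)C2 | intermediate (not isolated)
12 | 6,8-bis(6-benzyloxy-2-hydroxy-1-oxoindan-3-yl)-penta-O-benzylcatechin, stereoisomer mixture at indane C2 and C3 | c9ccccc9COc1ccc2c(c1)C(=O)C(O)C2c1c(OCc9ccccc9)c2c(c(C3C(O)C(=O)c4cc(OCc9ccccc9)ccc43)c1OCc9ccccc9)O[C@H](c1ccc(OCc9ccccc9)c(OCc9ccccc9)c1)[C@@H](OCc9ccccc9)C2 | intermediate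
13 | 6,8-bis(6-benzyloxy-2-hydroxy-1-oxo-1H-inden-3-yl)-penta-O-benzylcatechin (bis-diosphenol) | c9ccccc9COc1ccc2c(c1)C(=O)C(O)=C2c1c(OCc9ccccc9)c2c(c(C3=C(O)C(=O)c4cc(OCc9ccccc9)ccc43)c1OCc9ccccc9)O[C@H](c1ccc(OCc9ccccc9)c(OCc9ccccc9)c1)[C@@H](OCc9ccccc9)C2 | intermediate
14 | 6,8-bis[(2S,3R)-6-benzyloxy-2-hydroxy-1-oxoindan-3-yl]-penta-O-benzylcatechin (cis) | c9ccccc9COc1ccc2c(c1)C(=O)[C@@H](O)[C@H]2c1c(OCc9ccccc9)c2c(c([C@H]3c4ccc(OCc9ccccc9)cc4C(=O)[C@H]3O)c1OCc9ccccc9)O[C@H](c1ccc(OCc9ccccc9)c(OCc9ccccc9)c1)[C@@H](OCc9ccccc9)C2 | intermediate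
15 | 6,8-bis[(2S,3R)-2-acetoxy-6-benzyloxy-1-oxoindan-3-yl]-penta-O-benzylcatechin (cis; precursor of the key step) | c9ccccc9COc1ccc2c(c1)C(=O)[C@@H](OC(C)=O)[C@H]2c1c(OCc9ccccc9)c2c(c([C@H]3c4ccc(OCc9ccccc9)cc4C(=O)[C@H]3OC(C)=O)c1OCc9ccccc9)O[C@H](c1ccc(OCc9ccccc9)c(OCc9ccccc9)c1)[C@@H](OCc9ccccc9)C2 | intermediate
16 | 6,8-bis[(3S,4R)-3-acetoxy-7-benzyloxy-2-oxochroman-4-yl]-penta-O-benzylcatechin (3,4-cis; product of the key step) | c9ccccc9COc1ccc2c(c1)OC(=O)[C@@H](OC(C)=O)[C@H]2c1c(OCc9ccccc9)c2c(c([C@H]3c4ccc(OCc9ccccc9)cc4OC(=O)[C@H]3OC(C)=O)c1OCc9ccccc9)O[C@H](c1ccc(OCc9ccccc9)c(OCc9ccccc9)c1)[C@@H](OCc9ccccc9)C2 | intermediate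
17 | bis(diisobutylaluminium lactolate) of 16 (C2–O–Al(i-Bu)2 in each chroman) | c9ccccc9COc1ccc2c(c1)OC(O[Al](CC(C)C)CC(C)C)[C@@H](OC(C)=O)[C@H]2c1c(OCc9ccccc9)c2c(c([C@H]3c4ccc(OCc9ccccc9)cc4OC(O[Al](CC(C)C)CC(C)C)[C@H]3OC(C)=O)c1OCc9ccccc9)O[C@H](c1ccc(OCc9ccccc9)c(OCc9ccccc9)c1)[C@@H](OCc9ccccc9)C2 | intermediate (not isolated)
18 | 6,8-bis[(3S,4R)-2,3-diacetoxy-7-benzyloxychroman-4-yl]-penta-O-benzylcatechin, anomer mixture at both C2 | c9ccccc9COc1ccc2c(c1)OC(OC(C)=O)[C@@H](OC(C)=O)[C@H]2c1c(OCc9ccccc9)c2c(c([C@H]3c4ccc(OCc9ccccc9)cc4OC(OC(C)=O)[C@H]3OC(C)=O)c1OCc9ccccc9)O[C@H](c1ccc(OCc9ccccc9)c(OCc9ccccc9)c1)[C@@H](OCc9ccccc9)C2 | intermediate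
19 | 1,2-bis(benzyloxy)benzene | c1ccc(OCc2ccccc2)c(OCc2ccccc2)c1 | starting material
20 | 6,8-bis[(2R,3S,4R)-3-acetoxy-7-benzyloxy-2-(3,4-dibenzyloxyphenyl)chroman-4-yl]-penta-O-benzylcatechin | c9ccccc9COc1ccc2c(c1)O[C@H](c1ccc(OCc9ccccc9)c(OCc9ccccc9)c1)[C@@H](OC(C)=O)[C@H]2c1c(OCc9ccccc9)c2c(c([C@H]3c4ccc(OCc9ccccc9)cc4O[C@H](c4ccc(OCc9ccccc9)c(OCc9ccccc9)c4)[C@H]3OC(C)=O)c1OCc9ccccc9)O[C@H](c1ccc(OCc9ccccc9)c(OCc9ccccc9)c1)[C@@H](OCc9ccccc9)C2 | intermediate
21 | 6,8-bis[(2R,3S,4R)-7-benzyloxy-2-(3,4-dibenzyloxyphenyl)-3-hydroxychroman-4-yl]-penta-O-benzylcatechin | c9ccccc9COc1ccc2c(c1)O[C@H](c1ccc(OCc9ccccc9)c(OCc9ccccc9)c1)[C@@H](O)[C@H]2c1c(OCc9ccccc9)c2c(c([C@H]3c4ccc(OCc9ccccc9)cc4O[C@H](c4ccc(OCc9ccccc9)c(OCc9ccccc9)c4)[C@H]3O)c1OCc9ccccc9)O[C@H](c1ccc(OCc9ccccc9)c(OCc9ccccc9)c1)[C@@H](OCc9ccccc9)C2 | intermediate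
22 | fisetinidol-(4β→6)-catechin-(8←4β)-fisetinidol; upper units (2R,3S,4R), catechin (2R,3S) | Oc1ccc2c(c1)O[C@H](c1ccc(O)c(O)c1)[C@@H](O)[C@H]2c1c(O)c2c(c([C@H]3c4ccc(O)cc4O[C@H](c4ccc(O)c(O)c4)[C@H]3O)c1O)O[C@H](c1ccc(O)c(O)c1)[C@@H](O)C2 | target

Total step count: 16. Longest linear sequence: 15 steps (steps 1–4 and 6–16, from (+)-catechin).

Steps most likely to fail

1. Step 12. The acetoxy-bearing carbon C2 may migrate instead of the aryl carbon, so that oxygen enters on the wrong side of the carbonyl group. Alternatively the peracid may add so slowly to the hindered, conjugated ketone that oxidation of the alkoxyarenes takes over. The fallback moves the oxygen insertion to a stage where the competing group is an unsubstituted methylene. It sets out from bis-chalcone 9. An enantioselective reductive Heck cyclisation (Pd(OAc)2, (R)-3,5-Xyl-MeO-BIPHEP or its antipode, HCO2Na) should give the 6,8-bis[(3R)-6-benzyloxy-1-oxoindan-3-yl] compound F1. Baeyer–Villiger oxidation (mCPBA, CF3CO2H cat.), for which aryl migration is the normal course in 2-unsubstituted 1-indanones, should give the bis[(4R)-7-benzyloxy-2-oxochroman-4-yl] compound F2. Hydroxylation of the lactone enolates (KN(SiMe3)2, then the N-sulfonyloxaziridine of step 8) anti to the C4 aryl group should give the bis(trans-3-hydroxy lactone) F3. Mitsunobu inversion at C3 with acetic acid (PPh3, diisopropyl azodicarboxylate) then gives the cis acetate 16, where the route is rejoined.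

2. Step 10. The C1 carbonyl may be reduced after C2, or ketonisation of the hindered enol may be too slow for the dynamic resolution, so that conversion or cis selectivity suffers. The fallback sets out from 13 and uses hydrogenation of the alkene in place of hydride transfer to the carbonyl group. Acetylation (Ac2O, Et3N, DMAP) gives the bis(2-acetoxy-6-benzyloxy-1-oxo-1H-inden-3-yl) compound F4. Homogeneous asymmetric hydrogenation ([Rh(cod)2]BF4, a chiral bisphosphine such as Me-DuPhos of the handedness that delivers the (2S,3R) indanone units, H2 50 bar) then adds both hydrogen atoms to the same face of each C2=C3 bond and gives the cis acetate 15 directly, where the route is rejoined.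

3. Step 14. The C2 cation may be captured by the resorcinol-type ring A of a second molecule (oligomerisation) in competition with the weakly nucleophilic arene 19, or the C3 proton may be lost to give a chromene. The fallback uses an organometallic aryl donor in place of the neutral arene and sets out from 18. Me3SiBr (CH2Cl2, 0 °C) converts both anomeric acetates into the bis(3-acetoxy-2-bromochroman) F5. Bis[3,4-bis(benzyloxy)phenyl]zinc F6 is made from commercial 4-bromo-1,2-bis(benzyloxy)benzene by bromine–lithium exchange and addition of ZnBr2. In toluene/n-Bu2O at 90 °C it transfers its aryl group to C2, as in the arylzinc synthesis of aryl C-glycosides from glycosyl bromides with a participating 2-O-acyl group. Attack trans to the acetate gives 20, where the route is rejoined.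

Further compounds
F1 | step 12 | 6,8-bis[(3R)-6-benzyloxy-1-oxoindan-3-yl]-penta-O-benzylcatechin | c9ccccc9COc1ccc2c(c1)C(=O)C[C@H]2c1c(OCc9ccccc9)c2c(c([C@H]3c4ccc(OCc9ccccc9)cc4C(=O)C3)c1OCc9ccccc9)O[C@H](c1ccc(OCc9ccccc9)c(OCc9ccccc9)c1)[C@@H](OCc9ccccc9)C2
F2 | step 12 | 6,8-bis[(4R)-7-benzyloxy-2-oxochroman-4-yl]-penta-O-benzylcatechin | c9ccccc9COc1ccc2c(c1)OC(=O)C[C@H]2c1c(OCc9ccccc9)c2c(c([C@H]3c4ccc(OCc9ccccc9)cc4OC(=O)C3)c1OCc9ccccc9)O[C@H](c1ccc(OCc9ccccc9)c(OCc9ccccc9)c1)[C@@H](OCc9ccccc9)C2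
F3 | step 12 | 6,8-bis[(3R,4R)-7-benzyloxy-3-hydroxy-2-oxochroman-4-yl]-penta-O-benzylcatechin (3,4-trans) | c9ccccc9COc1ccc2c(c1)OC(=O)[C@H](O)[C@H]2c1c(OCc9ccccc9)c2c(c([C@H]3c4ccc(OCc9ccccc9)cc4OC(=O)[C@@H]3O)c1OCc9ccccc9)O[C@H](c1ccc(OCc9ccccc9)c(OCc9ccccc9)c1)[C@@H](OCc9ccccc9)C2
F4 | step 10 | 6,8-bis(2-acetoxy-6-benzyloxy-1-oxo-1H-inden-3-yl)-penta-O-benzylcatechin | c9ccccc9COc1ccc2c(c1)C(=O)C(OC(C)=O)=C2c1c(OCc9ccccc9)c2c(c(C3=C(OC(C)=O)C(=O)c4cc(OCc9ccccc9)ccc43)c1OCc9ccccc9)O[C@H](c1ccc(OCc9ccccc9)c(OCc9ccccc9)c1)[C@@H](OCc9ccccc9)C2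
F5 | step 14 | 6,8-bis[(3S,4R)-3-acetoxy-7-benzyloxy-2-bromochroman-4-yl]-penta-O-benzylcatechin (anomer mixture) | c9ccccc9COc1ccc2c(c1)OC(Br)[C@@H](OC(C)=O)[C@H]2c1c(OCc9ccccc9)c2c(c([C@H]3c4ccc(OCc9ccccc9)cc4OC(Br)[C@H]3OC(C)=O)c1OCc9ccccc9)O[C@H](c1ccc(OCc9ccccc9)c(OCc9ccccc9)c1)[C@@H](OCc9ccccc9)C2
F6 | step 14 | bis[3,4-bis(benzyloxy)phenyl]zinc | c1ccccc1COc1ccc(cc1OCc1ccccc1)[Zn]c1ccc(OCc2ccccc2)c(OCc2ccccc2)c1
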